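The route rests on closing the cis-fused α-methylene γ-lactone through the C7–C11 bond (elemane numbering). A phosphonoacetate carbanion tethered to O8 opens a C6–C7 epoxide on the opposite face of the cyclohexane, and the phosphonolactone is methylenated with formaldehyde in the same flask. The step exploits the ring pattern O6 trans to C11 across C6–C7 and C11 cis to O8 across C7–C8; in one operation it sets C7, frees O6 for the angelate and installs C13. The precursor is an epoxycyclohexane with the C8 phosphonoacetate, C9 methacrylate, C10 methyl/vinyl centre and a dioxolane-masked C5 acetaldehyde chain, made from 2-methylcyclohexenone.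

Key step: step 10

Remark on numbering and faces: C10 is the quaternary ring carbon, C5 to C9 follow around the ring, C11–C13 are the lactone carbons and C4/C15/C3 the side chain on C5. "Methyl face" is the ring face that carries the C10 methyl group; "vinyl face" is the other. Assumption: the ligand enantiomer in step 1 is the one that gives (S) at C5.

Step 1
Reactants: 1 2-methylcyclohex-2-en-1-one; 2 (1,3-dioxolan-2-ylmethyl)magnesium bromide; 3 acetaldehyde
Product: 5 (2R,3S)-3-(1,3-dioxolan-2-ylmethyl)-2-(1-hydroxyethyl)-2-methylcyclohexan-1-one (carbinol carbon as a mixture), via magnesium enolate 4 (not isolated)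
Conditions: Cu(OTf)2 (3 mol%), chiral imidazolinium salt (NHC precursor, 4 mol%), Et2O/THF, −30 °C; then MeCHO, −78 °C; aq. NH4Cl
Reagents that add atoms: none
Why: Copper-catalysed asymmetric conjugate addition of the Grignard reagent to the α-methyl enone sets C5 under ligand control, and aldol trapping of the regiodefined enolate 4 should take acetaldehyde on the face opposite the new C5 chain, so that methyl and chain end cis (tandem conjugate addition–aldol reaction).

Step 2
Reactants: 5 aldol adduct
Product: 6 (2S,3S)-2-ethenyl-3-(1,3-dioxolan-2-ylmethyl)-2-methylcyclohexan-1-one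
Conditions: Martin sulfurane (Ph2S[OC(CF3)2Ph]2), CH2Cl2, 0 °C → rt
Reagents that add atoms: none
Why: Dehydration of the secondary alcohol through its alkoxysulfonium ion (E2 elimination) can only take a hydrogen from the methyl group because C10 is quaternary, so it should give the vinyl group without retro-aldol cleavage.

Step 3
Reactants: 6 vinyl ketone
Product: 7 (5S,6S)-6-ethenyl-5-(1,3-dioxolan-2-ylmethyl)-6-methylcyclohex-2-en-1-one
Conditions: IBX, DMSO, 70 °C
Reagents that add atoms: none
Why: IBX dehydrogenation of the ketone can only form the C7=C8 enone, since C10 carries no hydrogen.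

Step 4
Reactants: 7 enone
Product: 8 allylic alcohol (C9 hydroxyl on the methyl face, cis to the C5 chain; C7=C8)
Conditions: NaBH4, CeCl3·7H2O, MeOH, −78 °C
Reagents that add atoms: none
Why: Luche 1,2-reduction; hydride should attack C9 axially from the vinyl face of the conformer with equatorial C5 chain and axial C10 methyl (the other conformer is blocked on both faces), as in the reduction of carvone to cis-carveol.

Step 5
Reactants: 8 allylic alcohol
Product: 9 cis-epoxy alcohol (C7–C8 epoxide and C9 hydroxyl both on the methyl face)
Conditions: VO(acac)2 (cat.), t-BuOOH, CH2Cl2, 0 °C → rt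
Reagents that add atoms: tert-butyl hydroperoxide, CC(C)(C)OO
Why: Hydroxyl-directed epoxidation delivers oxygen syn to the allylic C9 hydroxyl, and the allylic ring alkene should react far faster than the C10 vinyl group.

Step 6
Reactants: 9 cis-epoxy alcohol
Product: 11 cis-diol (C6=C7; C8 and C9 hydroxyls on the methyl face), via hydroxy selenide 10 (not isolated)
Conditions: (PhSe)2, NaBH4, EtOH, 80 °C; then H2O2, THF, 0 °C → rt
Reagents that add atoms: none
Why: The selenolate should open the epoxide trans-diaxially at C7, the carbon remote from the carbinol, and syn elimination of the selenoxide away from the C8 carbinol gives the transposed allylic alcohol (epoxide to allylic alcohol transposition by selenide opening and selenoxide elimination).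

Step 7
Reactants: 11 cis-diol
Product: 12 epoxy cis-diol (C6–C7 epoxide, C8 and C9 hydroxyls all on the methyl face)
Conditions: VO(acac)2 (cat.), t-BuOOH, CH2Cl2, 0 °C
Reagents that add atoms: tert-butyl hydroperoxide, CC(C)(C)OO
Why: Hydroxyl-directed epoxidation; the pseudoaxial allylic C8 hydroxyl, reinforced by the homoallylic C9 hydroxyl on the same face, should deliver oxygen to the methyl face of C6=C7.

Step 8
Reactants: 12 epoxy cis-diol; 13 diethylphosphonoacetic acid
Product: 14 epoxy phosphonoacetate (C8 ester oxygen on the vinyl face; epoxide and C9 hydroxyl on the methyl face)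
Conditions: PPh3, DIAD, THF, 0 °C → rt
Reagents that add atoms: none
Why: Mitsunobu esterification with SN2 inversion at C8 (the neopentyl-type C9 hydroxyl should stay untouched) turns the cis-diol into the trans pattern and places the ester anti to the epoxide.

Step 9
Reactants: 14 epoxy phosphonoacetate; 15 methacrylic anhydride
Product: 16 epoxy phosphonoacetate methacrylate (C9 methacrylate on the methyl face)
Conditions: DMAP (cat.), Et3N, CH2Cl2, rt
Reagents that add atoms: none
Why: DMAP-catalysed acylation of the one remaining hydroxyl; the amine bases are too weak to deprotonate the phosphonoacetate.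

Step 10
Reactants: 16 epoxy phosphonoacetate methacrylate
Product: 18 hydroxy α-methylene lactone (C6 hydroxyl on the methyl face; lactone cis-fused on the vinyl face), via phosphonolactone 17 (not isolated)
Conditions: KHMDS (1.05 equiv), THF (dilute), −78 °C → rt; then (CH2O)n, 0 °C → rt
Reagents that add atoms: paraformaldehyde (formaldehyde), C=O
Why: KHMDS deprotonates the phosphonoacetate, and the carbanion, held on the vinyl face by O8, attacks C7 anti to the epoxide C7–O bond; the C6 alkoxide then takes the acidic α-proton of 17, and the phosphonate carbanion undergoes Horner–Wadsworth–Emmons olefination with formaldehyde. The closest known reaction types are the lactone-forming opening of epoxides by phosphonoacetate or malonate carbanions and the telescoped intramolecular Michael addition–olefination of phosphonoacetate esters. The lactone closes in the 5-exo-tet mode (C7 inside the new ring, the breaking C7–O bond outside it). C7 is set by SN2 inversion, so C11 ends cis to O8 and trans to O6, C6 keeps its oxygen with retention, and the C11 centre of 17 is erased by the olefination. The step needs attack at C7 and not at C6 (6-endo, bridged δ-lactone), and attack on the epoxide and not on the methacrylate; the first should follow because only opening at C7 is trans-diaxial (Fürst–Plattner) in the half-chair that keeps O8, O9 and the C5 chain equatorial, the second from the intramolecular five-membered closure at high dilution.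

Step 11
Reactants: 18 hydroxy α-methylene lactone; 19 angelic acid
Product: 20 C6 angelate
Conditions: 19, 2,4,6-Cl3C6H2COCl, Et3N, toluene, rt; then 18, 80 °C
Reagents that add atoms: none
Why: Yamaguchi-type mixed-anhydride acylation without a nucleophilic catalyst, under which angelates should form without Z to E isomerisation to the tiglate; the axial C6 hydroxyl is the only free hydroxyl.

Step 12
Reactants: 20 C6 angelate
Product: 21 aldehyde (C5–CH2–CHO)
Conditions: TsOH·H2O (cat.), acetone/H2O, 45 °C
Reagents that add atoms: water, O
Why: Acid-catalysed acetal hydrolysis; the esters, lactone and alkenes should be stable to dilute acid, and O6 is already acylated, so no lactol can form.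

Step 13
Reactants: 21 aldehyde
Product: 22 target CNP0102441.1
Conditions: Me2N=CH2+ I− (Eschenmoser's salt, excess), Et3N, CH2Cl2, rt
Reagents that add atoms: Eschenmoser's salt (N,N-dimethylmethyleneiminium iodide), C=[N+](C)C.[I-]
Why: Mannich reaction of the aldehyde enol with the iminium salt and β-elimination of dimethylamine (aldehyde α-methylenation); only the aldehyde has an enolisable CH2, and excess iminium salt should scavenge the liberated amine before it adds to the α-methylene lactone.

Compound list
1 | 2-methylcyclohex-2-en-1-one | CC1=CCCCC1=O | starting material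
2 | (1,3-dioxolan-2-ylmethyl)magnesium bromide | Br[Mg]CC1OCCO1 | starting material
3 | acetaldehyde | CC=O | starting material
4 | bromomagnesium enolate (C9–O–MgBr, C9=C10) with the (S)-configured C5 chain | CC1=C(O[Mg]Br)CCC[C@H]1CC2OCCO2 | intermediate
5 | (2R,3S)-3-(1,3-dioxolan-2-ylmethyl)-2-(1-hydroxyethyl)-2-methylcyclohexan-1-one, hydroxyethyl trans to the C5 chain, carbinol carbon as a mixture | CC(O)[C@@]1(C)[C@H](CC2OCCO2)CCCC1=O | intermediate
6 | (2S,3S)-2-ethenyl-3-(1,3-dioxolan-2-ylmethyl)-2-methylcyclohexan-1-one | C=C[C@@]1(C)[C@H](CC2OCCO2)CCCC1=O | intermediate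
7 | (5S,6S)-6-ethenyl-5-(1,3-dioxolan-2-ylmethyl)-6-methylcyclohex-2-en-1-one | C=C[C@@]1(C)[C@H](CC2OCCO2)CC=CC1=O | intermediate
8 | allylic alcohol, C9–OH on the methyl face, C7=C8 | C=C[C@@]1(C)[C@H](CC2OCCO2)CC=C[C@@H]1O | intermediate
9 | cis-epoxy alcohol, C7–C8 epoxide and C9–OH on the methyl face | C=C[C@@]1(C)[C@H](CC2OCCO2)C[C@@H]3O[C@@H]3[C@@H]1O | intermediate
10 | hydroxy selenide, C7–SePh on the vinyl face, C8–OH and C9–OH on the methyl face | C=C[C@@]1(C)[C@H](CC2OCCO2)C[C@@H]([Se]c3ccccc3)[C@H](O)[C@@H]1O | intermediate
11 | cis-diol, C6=C7, C8–OH and C9–OH on the methyl face | C=C[C@@]1(C)[C@H](CC2OCCO2)C=C[C@H](O)[C@@H]1O | intermediate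
12 | epoxy cis-diol, C6–C7 epoxide, C8–OH and C9–OH on the methyl face | C=C[C@@]1(C)[C@H](CC2OCCO2)[C@@H]3O[C@@H]3[C@H](O)[C@@H]1O | intermediate
13 | diethylphosphonoacetic acid | OC(=O)CP(=O)(OCC)OCC | starting material
14 | epoxy phosphonoacetate, C8 ester oxygen on the vinyl face, epoxide and C9–OH on the methyl face | C=C[C@@]1(C)[C@H](CC2OCCO2)[C@@H]3O[C@@H]3[C@@H](OC(=O)CP(=O)(OCC)OCC)[C@@H]1O | intermediate
15 | methacrylic anhydride | CC(=C)C(=O)OC(=O)C(C)=C | starting material
16 | epoxy phosphonoacetate with C9 methacrylate | C=C[C@@]1(C)[C@H](CC2OCCO2)[C@@H]3O[C@@H]3[C@@H](OC(=O)CP(=O)(OCC)OCC)[C@@H]1OC(=O)C(=C)C | intermediate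
17 | α-(diethoxyphosphoryl) lactone, cis-fused at C7–C8, C6–OH on the methyl face, C11 as a mixture | C=C[C@@]1(C)[C@H](CC3OCCO3)[C@H](O)[C@H]2C(P(=O)(OCC)OCC)C(=O)O[C@H]2[C@@H]1OC(=O)C(=C)C | intermediate
18 | hydroxy α-methylene lactone | C=C[C@@]1(C)[C@H](CC3OCCO3)[C@H](O)[C@H]2C(=C)C(=O)O[C@H]2[C@@H]1OC(=O)C(=C)C | intermediate
19 | angelic acid, (Z)-2-methylbut-2-enoic acid | C/C=C(/C)C(=O)O | starting material
20 | C6 angelate, dioxolane still in place | C=C[C@@]1(C)[C@H](CC3OCCO3)[C@H](OC(=O)/C(C)=C\C)[C@H]2C(=C)C(=O)O[C@H]2[C@@H]1OC(=O)C(=C)C | intermediate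
21 | aldehyde, C5–CH2–CHO | C=C[C@@]1(C)[C@H](CC=O)[C@H](OC(=O)/C(C)=C\C)[C@H]2C(=C)C(=O)O[C@H]2[C@@H]1OC(=O)C(=C)C | intermediate
22 | CNP0102441.1: angelate at C6 and methacrylate at C9 on the methyl face, lactone oxygen at C8 and C11 at C7 on the vinyl face, 2-substituted acrolein at C5 | C=C[C@@]1(C)[C@H](C(=C)C=O)[C@H](OC(=O)/C(C)=C\C)[C@H]2C(=C)C(=O)O[C@H]2[C@@H]1OC(=O)C(=C)C | target

Total step count: 13. Longest linear sequence: 13 steps (1 to 22).

Steps most likely to fail

1. Step 10 (key step). The stabilised carbanion may open the neutral epoxide too slowly, so that on warming conjugate addition to the methacrylate, acyl transfer or cyclopropane formation by phosphoryl transfer to the C6 alkoxide take over. The fallback sets out from 12 and comes back at 18; it keeps the same ring closure but uses the classical malonate–epoxide alkylation and a decarboxylative methylenation. Mitsunobu esterification of 12 with allyl hydrogen malonate (PPh3, DIAD) would give the C8 allyl malonate F1. Methacrylic anhydride/DMAP would give the C9 methacrylate F2. Cs2CO3 in DMF should close the lactone to the α-allyloxycarbonyl hydroxy lactone F3. Pd(PPh3)4/morpholine would free the α-carboxy lactone F4, and aqueous formaldehyde, Et2NH and NaOAc/AcOH would give 18 by decarboxylative Mannich methylenation.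

2. Step 1. Facial discrimination by the chiral copper catalyst may be poor with this oxygen-bearing Grignard reagent on the α-methyl enone, or the aldolate may revert during trapping. The fallback sets out from 2 (with commercial cyclohex-2-en-1-one) and comes back at 5; it moves the asymmetric step to the unsubstituted enone and builds the quaternary centre separately. CuBr·SMe2 with the ferrocenyl diphosphine 1-[2-(diphenylphosphino)ferrocenyl]ethyldicyclohexylphosphine (Josiphos type, enantiomer chosen for 3S), then MeI/DMPU, would give the trans-2-methyl ketone F5. TMSCl/NaI/Et3N in MeCN would give the more substituted silyl enol ether F6. MeLi followed by acetaldehyde at −78 °C would give 5.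

3. Step 8. Displacement at the C8 carbinol, flanked by the epoxide and the hindered C9 centre, may be slow, so that elimination or return of the diol competes. The fallback sets out from 11 and comes back at 14; it moves the inversion to the allylic stage. Mitsunobu esterification of 11 with 13 would give the allylic phosphonoacetate F7 (C8 ester on the vinyl face, C9–OH free). VO(acac)2/t-BuOOH, now directed by the homoallylic C9 hydroxyl, should then give 14.

Further compounds
F1 | step 10 | epoxy C8 allyl malonate, C9–OH free | C=C[C@@]1(C)[C@H](CC2OCCO2)[C@@H]3O[C@@H]3[C@@H](OC(=O)CC(=O)OCC=C)[C@@H]1O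
F2 | step 10 | epoxy C8 allyl malonate C9 methacrylate | C=C[C@@]1(C)[C@H](CC2OCCO2)[C@@H]3O[C@@H]3[C@@H](OC(=O)CC(=O)OCC=C)[C@@H]1OC(=O)C(=C)C
F3 | step 10 | α-allyloxycarbonyl hydroxy lactone | C=C[C@@]1(C)[C@H](CC3OCCO3)[C@H](O)[C@H]2C(C(=O)OCC=C)C(=O)O[C@H]2[C@@H]1OC(=O)C(=C)C
F4 | step 10 | α-carboxy hydroxy lactone | C=C[C@@]1(C)[C@H](CC3OCCO3)[C@H](O)[C@H]2C(C(=O)O)C(=O)O[C@H]2[C@@H]1OC(=O)C(=C)C
F5 | step 1 | trans-(3S)-3-(1,3-dioxolan-2-ylmethyl)-2-methylcyclohexan-1-one | C[C@H]1[C@H](CC2OCCO2)CCCC1=O
F6 | step 1 | trimethylsilyl enol ether (C9–OSiMe3, C9=C10) of F5 | CC1=C(O[Si](C)(C)C)CCC[C@H]1CC2OCCO2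
F7 | step 8 | allylic phosphonoacetate, C8 ester on the vinyl face, C9–OH on the methyl face, C6=C7 | C=C[C@@]1(C)[C@H](CC2OCCO2)C=C[C@@H](OC(=O)CP(=O)(OCC)OCC)[C@@H]1O
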